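(The numbers in the tables stem from a simulated flask with constants of no real substance.)

| flask | substrate | coupling partner | free catalyst | remark | time |
|---|---|---|---|---|---|
| red | 0.10 M | 0.20 M | 5 mM | run made earlier |  |
| grey | 0.10 M | 0.20 M | 3.4 mM | run made earlier |  |
| ochre | 0.10 M | 0.20 M | 7.5 mM | run made earlier |  |
| delta | 0.10 M | 0.200 M | 5.0 mM | a closed flask charged with all of it at once and left for 8.0 min | 8.0 min |
| beta | 0.10 M | 0.200 M | 5.0 mM | a single well-mixed tank run continuously and read at steady state, 40.0 min in it on average |  |
| gamma | 0.10 M (fed, over 8.00 min) | 0.200 M | 5.0 mM | all but substrate at the start; substrate goes in evenly over 8.00 min, the run ends at 8.0 min | 8.0 min |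
| alpha | 0.10 M | 0.200 M | 5.0 mM | a single well-mixed tank run continuously and read at steady state, 8.0 min in it on average |  |

- red (time / min: target / %, substrate / %): 0.417: 0, 102; 0.667: 0, 98; 0.833: 2, 97; 1.33: 8, 95; 2.00: 9, 89; 3.00: 14, 85; 5.00: 21, 73
- grey (time / min: target / %, substrate / %): 1.00: 6, 97; 2.00: 7, 89; 3.00: 10, 90; 4.00: 12, 82; 5.00: 18, 81; 6.00: 17, 77
- ochre (time / min: target / %, substrate / %): 1.00: 7, 91; 2.00: 16, 80; 3.00: 19, 73; 4.00: 24, 70; 5.00: 29, 63; 6.00: 38, 54

(each reading ± 2 percentage points)

- the stated concentrations are those of everything mixed, before any reaction; amounts are the same in each set-up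
- the feed brings no volume worth counting
- the earlier runs were made in a closed, stirred flask

1. the set-up with the highest amount of target at the outlet or at the end, in percent of the substrate put in ("none" if the first two lie within 2 percentage points) (delta / beta / gamma / alpha / none)
2. amount of target at the outlet or at the end, in percent of the substrate put in, delta
3. amount of target at the outlet or at the end, in percent of the substrate put in, beta
4. amount of target at the outlet or at the end, in percent of the substrate put in, gamma
5. amount of target at the outlet or at the end, in percent of the substrate put in, alpha

Late readings show the most: the substrate of the ochre run stands at 54% after 6.00 min and is still falling, so the end state the runs point to is a flask without substrate. The coupling partner is charged at twice the substrate, so substrate is the limiting reagent. But the asked times stop short of that end, so the question is how fast it is approached.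

Take the last substrate reading of a run, and divide minus the logarithm of the fraction left by c·t, where c is the free catalyst charged and t the time. This catalyst-specific rate constant κ comes to 12.8 M⁻¹ min⁻¹ in grey and 13.7 M⁻¹ min⁻¹ in ochre, though ochre holds twice the catalyst. So the readings bear first order in catalyst, while first order in substrate, a pseudo-first-order loss, stays an assumption of this reckoning. With red, the mean is 13.0 M⁻¹ min⁻¹.

The clock N = κ·c·t is then 0.521 for delta, gamma and alpha, and 2.61 for beta, with the mean residence time as t in the tanks. If the loss is first order in substrate with κ·c constant, a closed flask keeps e^(−N) of its substrate, a tank at steady state keeps the reciprocal of one plus N, and a flask dosed evenly up to the end of the run keeps (one minus e^(−N)) over N. The readings put target at 78.1% of the substrate consumed.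

This reckoning gives delta 31.7%, alpha 26.8%, beta 56.4% and gamma 17.2%.

The forecast differs slightly, with delta 32%, alpha 27%, beta 55% and gamma 18%, and it names beta: “Beta is best because of its long residence time.”

The flasks give delta 30.8%, beta 59.5%, gamma 21.9% and alpha 27.7%, so the best is beta.

    coupling partner + free catalyst ⇌ catalyst intermediate A (K = 20.0 M⁻¹, k = 460 M⁻¹ min⁻¹)
    catalyst intermediate A → catalyst intermediate B (k = 6.22 min⁻¹)
    catalyst intermediate B ⇌ by-product + catalyst intermediate C (K = 2.67 M, k = 6.16 min⁻¹)
    substrate + catalyst intermediate C ⇌ catalyst intermediate D (K = 27.0 M⁻¹, k = 53.5 M⁻¹ min⁻¹)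
    catalyst intermediate D → free catalyst + target (k = 4.66 min⁻¹)
    target ⇌ isomer of the product (K = 0.430, k = 0.185 min⁻¹)

The clock of delta puts its substrate at 59.4%, and delta holds 58.4% at 8.00 min, with 6.21% of the catalyst charged free and 42.5% as catalyst intermediate C. A neighbour of gamma, charged with 0.013 M of free catalyst, has a clock of 1.36, so the dosed reckoning leaves it 54.8% of the substrate and gives 35.3% target. That neighbour ends with 39.9% substrate and 45.1% target.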